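Slowness arrives late in these flasks, and the way it arrives is what I want to read.

| flask | Z | time |
|---|---|---|
| north-west | 0.250 M |  |
| south-west | 0.380 M |  |
| west | 0.610 M | 10 min |

| north-west run: time / min | north-west run: [J] / M | south-west run: time / min | south-west run: [J] / M |
|---|---|---|---|
| 0.76 | 0.017 | 0.76 | 0.023 |
| 2.3 | 0.043 | 2.3 | 0.076 |
| 4.4 | 0.061 | 4.4 | 0.112 |
| 7.0 | 0.076 | 7.0 | 0.130 |
| 10 | 0.082 | 10 | 0.139 |

(readings scatter by 0.003 M)

- order of the initial rate in [Z], near the charge of the north-west run, the rate being that where two percent of its Z are J (one fixed amount of J, the same in the runs compared)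
- J in the west run at 10 min, as a share of the Z charged

- Overall: Z -> J.
- Constant volume, constant temperature.
- An order is taken over about fifteen percent of the charge, up and down.

In the north-west run, J rises at 0.0187 M min⁻¹ over the first 2.3 min and at 0.00200 M min⁻¹ over the last stretch, so the first slope is ten times the last. The knee stands at nearly one place: at 2.3 min the north-west run has 52.4% of its final reading and the south-west run 54.7%. The readings at 10 min differ, though, at 32.8% of the charge in the north-west run and 36.6% in the south-west run.

So I freeze one number. At 10 min the two runs give 1.26, my charge exponent: the logarithm of the ratio of J at one time over the logarithm of the ratio of the charges, an apparent order. At 0.76 min the two readings differ by only twice the scatter, so for the order asked I take the pair at 2.3 min, which gives 1.36, and I commit to that.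

Carried to the west run, these exponents draw a curve with 0.145 M at 2.3 min, a mean slope of 0.0630 M min⁻¹ up to there, and 0.252 M at 10 min, which is 41.4% of the charge.

The forecast says an order of 0.5 and 35%, both lower than mine, and calls its order “well below one and suggests saturation”.

The flask gives an order of 1.1 and 40.7%.

    2 Z ⇌ Q + Z (0.8160 M⁻¹ min⁻¹, 2.022 M⁻¹ min⁻¹)
    Q → J (0.6780 min⁻¹)
    Z → J (0.04398 min⁻¹)
    Z → Vy (0.2334 min⁻¹)

From the south-west run to the west run, the exponent at 10 min comes to 1.23 against my 1.26, and the rate exponent, from the south-west run's rate at 1.6 times the north-west run's where both have made one fixed amount of J, comes to 1.10 against my 1.36. While Z is there it goes to Q by the pair step, which also runs back, to Vy, and straight to J more slowly than to Vy, and Q passes on to J at 0.678 min⁻¹. At the start of the west run Q forms at 0.304 M min⁻¹ against 0.142 M min⁻¹ for Vy, and at the start of the north-west run at 0.0510 M min⁻¹ against 0.0583 M min⁻¹.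

The numbers in the tables were generated by integration for an exercise; scatter was added.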